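**Assumptions**
- (2E,6E)-farnesyl acetate and 5-hydroxy-2-methoxybenzaldehyde are commercially available.
- The two ring-C diastereomers formed in Step 16 can be separated by chromatography.
- I read the target as follows: normal drimane configuration (5α-H, 9α-H, 10β-Me), 4β-Me axial, 4α-CH2OH equatorial, Δ7, and a 6-alkyl epoxydon ring attached through C11.

**Retrosynthesis**
1. The epoxy-enone-ol comes from a quinone monoketal: nucleophilic epoxidation of the unhindered enone, Luche reduction of the ketone, then ketal hydrolysis and desilylation. The monoketal comes from PIDA oxidation of a 4-methoxyphenol.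
2. The C11–aryl bond is made by Negishi coupling of a drimenyl iodide with a protected bromophenol.
3. Rings A and B are formed in one step by epoxide-initiated polyene cyclization. The epoxide comes from Sharpless epoxidation of 12-hydroxyfarnesyl acetate.
4. The (E)-CH2OR terminus of that alkene fixes the equatorial 4α-CH2OR and axial 4β-Me. The 3-OH is a traceless by-product and is removed by Barton–McCombie deoxygenation.
5. Ring order: A and B at Step 4, then the benzene ring (commercial) is attached at Step 13, then dearomatised and epoxidised at Steps 15–16.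

**Step 1**
Reactants: 1 (2E,6E)-farnesyl acetate
Product: 2 (2E,6E,10E)-12-hydroxyfarnesyl acetate
Conditions: SeO2 (cat.), salicylic acid, TBHP, CH2Cl2, rt
Reagents that add atoms: SeO2 (O=[Se]=O) supplies the O; TBHP (CC(C)(C)OO) is the re-oxidant
Why: Riley/Sharpless allylic oxidation of the terminal trisubstituted alkene occurs at the methyl trans to the chain, which gives the (E)-CH2OH (modest yield).

**Step 2**
Reactants: 2
Product: 3 (10S,11S)-10,11-epoxy-12-hydroxyfarnesyl acetate
Conditions: Ti(OiPr)4, L-(+)-DET, TBHP, 4 Å MS, CH2Cl2, –20 °C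
Reagents that add atoms: TBHP (CC(C)(C)OO) supplies the epoxide O
Why: Sharpless asymmetric epoxidation acts only on the allylic-alcohol alkene. L-(+)-DET sets C10 as S (the configuration that leads to 3β-O and the normal series), and the trans epoxide keeps CH2OH trans to the chain.

**Step 3**
Reactants: 3
Product: 4 (its 12-O-TBS ether)
Conditions: TBSCl, imidazole, DMF, 0 °C to rt
Reagents that add atoms: TBSCl (CC(C)(C)[Si](C)(C)Cl)
Why: Silylation of the primary alcohol protects it from the Lewis acid in Step 4. No stereocentre changes.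

**Step 4**
Reactants: 4
Product: 5 (3β-hydroxy-4α-(TBSOCH2)-drim-8(12)-en-11-yl acetate)
Conditions: SnCl4, CH2Cl2, –78 °C
Reagents that add atoms: none
Why: Epoxide-initiated cation–olefin cyclization (chair–chair) gives the trans-decalin with 5α-H, 10β-Me and 9α-H. The (10S)-epoxide gives 3β-OH. The E geometry puts CH2OTBS equatorial (4α) and Me axial (4β). Cation capture by loss of a C12 proton gives the exocyclic alkene (mixture of alkene isomers, separated).

**Step 5**
Reactants: 5
Product: 6 (its 3-O-phenyl thionocarbonate)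
Conditions: PhOC(S)Cl, DMAP, pyridine, MeCN, rt
Reagents that add atoms: phenyl chlorothionoformate (S=C(Cl)Oc1ccccc1)
Why: This activates the hindered equatorial 3-OH for radical deoxygenation.

**Step 6**
Reactants: 6
Product: 7 (3-deoxy compound)
Conditions: Bu3SnH, AIBN, PhMe, 90 °C
Reagents that add atoms: none (H only)
Why: Barton–McCombie deoxygenation removes the C3 oxygen and leaves no new stereocentre (C3 becomes CH2). The alkene, acetate and TBS ether survive.

**Step 7**
Reactants: 7
Product: 8 (11-alcohol)
Conditions: K2CO3, MeOH, rt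
Reagents that add atoms: none
Why: Mild methanolysis removes the acetate, and the primary TBS ether is stable under these conditions.

**Step 8**
Reactants: 8
Product: 9 (4α-(TBSOCH2)-drim-7-en-11-ol)
Conditions: Co(salen)Cl (cat.), PhSiH3 (cat.), PhMe, rt
Reagents that add atoms: none
Why: Co–H hydrogen-atom transfer to the exocyclic CH2 gives a tertiary C8 radical, and the kinetically accessible C7–H is lost to give the trisubstituted Δ7 alkene. C9 is untouched, so 9α-H is retained.

**Step 9**
Reactants: 9
Product: 10 (11-iodide)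
Conditions: I2, PPh3, imidazole, CH2Cl2, 0 °C to rt
Reagents that add atoms: I2 (II)
Why: Appel/Garegg–Samuelsson iodination converts the primary alcohol to the iodide with no stereochemical change.

**Step 10**
Reactants: 11 (5-hydroxy-2-methoxybenzaldehyde)
Product: 12 (4-bromo-5-hydroxy-2-methoxybenzaldehyde)
Conditions: NBS, CH2Cl2, 0 °C
Reagents that add atoms: NBS (O=C1CCC(=O)N1Br)
Why: Electrophilic aromatic bromination goes ortho to the OH and para to the CHO, the least hindered activated site.

**Step 11**
Reactants: 12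
Product: 13 (4-bromo-5-hydroxy-2-methoxybenzyl alcohol)
Conditions: NaBH4, MeOH, 0 °C
Reagents that add atoms: none
Why: Chemoselective hydride reduction of the aldehyde.

**Step 12**
Reactants: 13
Product: 14 (bis-TBS ether: aryl O-TBS and benzylic O-TBS)
Conditions: TBSCl (2.5 equiv), imidazole, DMF, rt
Reagents that add atoms: TBSCl (CC(C)(C)[Si](C)(C)Cl)
Why: Both OH groups are silylated so that the aryl bromide tolerates organozinc chemistry.

**Step 13**
Reactants: 10 and 14
Product: 15 (C11-aryl drimane)
Conditions: Zn, LiCl, I2 (cat.), THF, 50 °C, then 14, Pd-PEPPSI-IPent, THF/NMP, 60 °C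
Reagents that add atoms: none
Why: Negishi coupling joins the primary alkylzinc to the aryl bromide, forming the Ca–C11 bond with retention of all drimane stereocentres.

**Step 14**
Reactants: 15
Product: 16 (free phenol at Cf)
Conditions: K2CO3, MeOH, rt
Reagents that add atoms: none
Why: Aryl silyl ethers cleave under mild base much faster than alkyl TBS ethers, so this is chemoselective.

**Step 15**
Reactants: 16
Product: 17 (quinone monoketal: Cf=O, Cc(OMe)2)
Conditions: PhI(OAc)2, MeOH, 0 °C
Reagents that add atoms: MeOH (CO)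
Why: Hypervalent-iodine oxidative dearomatization of a 4-methoxyphenol traps the phenoxonium ion with methanol at the para carbon. This puts the ketone at Cf and the ketal at Cc, as needed for the regiochemistry of Step 16.

**Step 16**
Reactants: 17
Product: 18 (Ca–Cb epoxy-enone ketal)
Conditions: 30% H2O2, NaOH (cat.), THF/MeOH, 0 °C
Reagents that add atoms: H2O2 (OO)
Why: Weitz–Scheffer epoxidation occurs selectively at the Ca=Cb enone, whose β-carbon is unsubstituted; the Cd=Ce enone has a substituted β-carbon and is unreactive. The face is controlled by the chiral terpene side chain, and the diastereomer with the target Ca/Cb configuration is isolated.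

**Step 17**
Reactants: 18
Product: 19 (Cf-alcohol)
Conditions: NaBH4, CeCl3·7H2O, MeOH, –78 °C
Reagents that add atoms: none
Why: Luche reduction of the ketone. The bulky Ca-CH2R group blocks its own face, so hydride enters syn to the epoxide O and the OH ends up trans to the epoxide, as in the target.

**Step 18**
Reactants: 19
Product: 20 Epoxypholamin A
Conditions: 48% aq. HF, MeCN, 0 °C to rt
Reagents that add atoms: water (O), which supplies the new ketone oxygen
Why: One pot removes both TBS ethers and hydrolyses the dimethyl ketal to the enone at Cc, which is the target.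

**Compound list**

| # | Name | SMILES | Role |
|---|---|---|---|
| 1 | (2E,6E)-farnesyl acetate | CC(C)=CCC/C(C)=C/CC/C(C)=C/COC(C)=O | starting material |
| 2 | (2E,6E,10E)-12-hydroxyfarnesyl acetate | CC(=O)OC/C=C(C)/CC/C=C(C)/CC/C=C(C)/CO | intermediate |
| 3 | (10S,11S)-10,11-epoxy-12-hydroxyfarnesyl acetate | CC(=O)OC/C=C(C)/CC/C=C(C)/CC[C@@H]1O[C@@]1(C)CO | intermediate |
| 4 | 12-O-TBS ether of 3 | CC(=O)OC/C=C(C)/CC/C=C(C)/CC[C@@H]1O[C@@]1(C)CO[Si](C)(C)C(C)(C)C | intermediate |
| 5 | 3β-hydroxy-4α-(TBSOCH2)-drim-8(12)-en-11-yl acetate | C=C1CC[C@H]2[C@](C)(CO[Si](C)(C)C(C)(C)C)[C@@H](O)CC[C@]2(C)[C@H]1COC(C)=O | intermediate |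
| 6 | 3-O-phenyl thionocarbonate of 5 | C=C1CC[C@H]2[C@](C)(CO[Si](C)(C)C(C)(C)C)[C@@H](OC(=S)Oc3ccccc3)CC[C@]2(C)[C@H]1COC(C)=O | intermediate |
| 7 | 3-deoxy compound | C=C1CC[C@H]2[C@](C)(CO[Si](C)(C)C(C)(C)C)CCC[C@]2(C)[C@H]1COC(C)=O | intermediate |
| 8 | 11-alcohol (Δ8(12)) | C=C1CC[C@H]2[C@](C)(CO[Si](C)(C)C(C)(C)C)CCC[C@]2(C)[C@H]1CO | intermediate |
| 9 | 4α-(TBSOCH2)-drim-7-en-11-ol | CC1=CC[C@H]2[C@](C)(CO[Si](C)(C)C(C)(C)C)CCC[C@]2(C)[C@H]1CO | intermediate |
| 10 | 11-iodo analogue of 9 | CC1=CC[C@H]2[C@](C)(CO[Si](C)(C)C(C)(C)C)CCC[C@]2(C)[C@H]1CI | intermediate |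
| 11 | 5-hydroxy-2-methoxybenzaldehyde | O=Cc1cc(O)ccc1OC | starting material |
| 12 | 4-bromo-5-hydroxy-2-methoxybenzaldehyde | O=Cc1cc(O)c(Br)cc1OC | intermediate |
| 13 | (4-bromo-5-hydroxy-2-methoxyphenyl)methanol | OCc1cc(O)c(Br)cc1OC | intermediate |
| 14 | bis-TBS ether of 13 | CC(C)(C)[Si](C)(C)OCc1cc(O[Si](C)(C)C(C)(C)C)c(Br)cc1OC | intermediate |
| 15 | C11-aryl drimane (three silyl ethers) | CC1=CC[C@H]2[C@](C)(CO[Si](C)(C)C(C)(C)C)CCC[C@]2(C)[C@H]1Cc1cc(OC)c(CO[Si](C)(C)C(C)(C)C)cc1O[Si](C)(C)C(C)(C)C | intermediate |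
| 16 | phenol from 15 | CC1=CC[C@H]2[C@](C)(CO[Si](C)(C)C(C)(C)C)CCC[C@]2(C)[C@H]1Cc1cc(OC)c(CO[Si](C)(C)C(C)(C)C)cc1O | intermediate |
| 17 | quinone monoketal | CC1=CC[C@H]2[C@](C)(CO[Si](C)(C)C(C)(C)C)CCC[C@]2(C)[C@H]1CC3=CC(OC)(OC)C(CO[Si](C)(C)C(C)(C)C)=CC3=O | intermediate |
| 18 | epoxy-enone ketal | CC1=CC[C@H]2[C@](C)(CO[Si](C)(C)C(C)(C)C)CCC[C@]2(C)[C@H]1C[C@@]34O[C@@H]3C(OC)(OC)C(CO[Si](C)(C)C(C)(C)C)=CC4=O | intermediate |
| 19 | epoxy alcohol ketal | CC1=CC[C@H]2[C@](C)(CO[Si](C)(C)C(C)(C)C)CCC[C@]2(C)[C@H]1C[C@@]34O[C@@H]3C(OC)(OC)C(CO[Si](C)(C)C(C)(C)C)=C[C@H]4O | intermediate |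
| 20 | Epoxypholamin A | CC1=CC[C@H]2[C@](C)(CO)CCC[C@]2(C)[C@H]1C[C@@]12O[C@@H]1C(=O)C(CO)=C[C@H]2O | target |

**Step count:** 18 steps in total, including the three aryl-preparation steps (Steps 10–12). The longest linear sequence is 15 steps: Steps 1–9, then 13, then 14–18.

**Three steps most likely to fail**
1. **Step 4 (epoxy-polyene cyclization).** The CH2OTBS group next to the epoxide carbon destabilises the incipient cation, and alkene isomers and monocyclic products are likely.
   - Fallback: cyclise the standard gem-dimethyl (3S)-epoxyfarnesyl acetate instead. Then oxidise the 3-OH to the ketone, make the oxime, and use Pd(OAc)2/PhI(OAc)2 C–H acetoxylation of the near-eclipsed equatorial 4α-methyl, followed by Wolff–Kishner reduction at C3.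
2. **Step 13 (Negishi coupling).** The β-branched alkylzinc and the ortho-silyloxy aryl bromide are both hindered, so β-hydride elimination or protodemetalation may compete.
   - Fallback: switch the polarity of the coupling. Oxidise 9 to the 11-aldehyde (DMP) and add the aryllithium from 14. Then deoxygenate the benzylic alcohol (Barton–McCombie) or use Et3SiH/TFA (which may attack the Δ7 alkene).
3. **Step 16 (epoxidation facial selectivity).** Only remote, weak substrate control is available, so a mixture of ring-C diastereomers is expected.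
   - Fallback: use catalyst-controlled asymmetric nucleophilic epoxidation, such as La–BINOL–Ph3P=O with cumene hydroperoxide or a cinchona phase-transfer catalyst, chosen to give the matched face.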